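Slowness was the first thing I read from the earlier runs, so I counted progress in turnovers: the number of time constants elapsed, which is minus the natural log of the share of starting material not yet turned into product.

| setting | midnight | autumn | Tuesday's | Monday's | Friday's | Thursday's | Sunday's |
|---|---|---|---|---|---|---|---|
| starting material | 16 mM | 16 mM | 16 mM | 16 mM | 16 mM | 16 mM | 16 mM |
| partner | 9.4 mM | 110 mM | 8.00 mM | 80.0 mM | 50.0 mM | 24.0 mM | 12.0 mM |
| remark | run made earlier | run made earlier |  |  |  |  |  |
| time |  |  | 25 min | 25 min | 25 min | 25 min | 25 min |

| midnight: time / min | midnight: product / % | autumn: time / min | autumn: product / % |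
|---|---|---|---|
| 6.00 | 12 | 3.00 | 48 |
| 12.0 | 15 | 8.00 | 69 |
| 20.0 | 20 | 15.0 | 78 |
| 25.0 | 20 | 25.0 | 83 |

(scatter of a reading: 1.5 percentage points)



1. ranking by amount of product, in percent of the starting material charged, from high to low, at 25 min (Tuesday's / Monday's / Friday's / Thursday's / Sunday's)
2. the same order at 3.0 h (Tuesday's / Monday's / Friday's / Thursday's / Sunday's)
3. the amount of product, in percent of the starting material charged of the flask you put first, at 25 min
4. the amount of product, in percent of the starting material charged of the flask you put last, at 25 min

How many turnovers did a flask make by 25 min? The midnight run read 0.223 and the autumn run 1.77. Dividing by the partner charged gave the turnover yield, turnovers per mM of partner at 25 min: a reading of 0.0237 mM⁻¹ for midnight and 0.0161 mM⁻¹ for autumn.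

Could that drift in yield reorder the flasks? The yield moved by a factor of 1.47, less than the factor of 11.7 between the partner charges of the two runs. So I ranked the flasks by partner. Each end took the yield of its nearer run, which gave Tuesday's 17.3% and Monday's 72.4%.

Could 3.0 h reorder them? Taking one partner per product, partner is the limiting reagent in Tuesday's and Sunday's, with ceilings of 50.0% and 75.0%. These ceilings rise in the same order as the ranking, so I kept it.

The forecast gave Monday's > Friday's > Thursday's > Sunday's > Tuesday's at 25 min and Monday's > Friday's > Thursday's > Sunday's > Tuesday's at 3.0 h, with Monday's at 75% and Tuesday's at 17%: “more partner gives more product”. Its figure for Monday's stood above mine.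

The flasks gave Monday's > Friday's > Thursday's > Sunday's > Tuesday's at 25 min, with Monday's at 76.6% and Tuesday's at 17.5%, and Monday's > Friday's > Thursday's > Sunday's > Tuesday's at 3.0 h.

    starting material + partner → intermediate A (k = 2.73 L mol⁻¹ min⁻¹)
    starting material ⇌ intermediate B (K = 0.520, k = 0.0591 min⁻¹)
    starting material ⇌ intermediate C (K = 2.60, k = 0.0605 min⁻¹)
    intermediate A ⇌ product (K = 43.0, k = 2.07 min⁻¹)

Monday's delivered a turnover yield of 0.0182 mM⁻¹, more than autumn's and less than midnight's. On Sunday's, midnight's yield gives 24.8% against the 24.8% found. Neither Monday's nor Tuesday's had come to rest at 25 min. Left ten times as long, Monday's reached 97.3% at 250 min, which is 3.61 turnovers, against 1.45 at 25 min. Over the same stretch Tuesday's gained more points than Monday's and reached 42.0% at 250 min, with 13.9% of its partner left.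

All runs were generated by integration with constants of no real substance.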